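**Assumption:** the SMILES is read as ring (1S,3S,4S) with Br, Cl and the side chain all equatorial (Br/Cl trans), and pyran C3 as R. Catalyst enantiomers named are those expected to give the stated product and would be confirmed on the first run. The route is a paper design; nothing here has been run.

## Retrosynthetic overview

1. Dihydropyran (made last): the enol-ether C–O bond comes from cyclodehydration of a δ-hydroxy methyl ketone; C3–Br comes from SN2 bromide opening of an (S)-epoxide made by Shi epoxidation of a prenyl group.
2. Side chain: α-prenylation of a cyclohexylacetic Weinreb amide, then MeMgBr.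
3. Ring halides: the trans-diequatorial sec-Br/tert-Cl pair comes from the trans-diaxial tert-Br/sec-Cl isomer by 1,2-halogen interchange; that isomer comes from an α-chloro ketone (Me addition, then OH→Br).
4. Key step: enantioselective α-chlorination that desymmetrises a Cs-symmetric 4-substituted cyclohexanone, setting ring C1 and the neighbouring halogen-bearing carbon together.
5. The symmetric ketone comes from partial hydrogenation of 4-hydroxyphenylacetic acid. Ring order: cyclohexane first (from the arene), dihydropyran last.

## Forward route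

**Step 1**
Reactants: 1, 4-hydroxyphenylacetic acid
Product: 2, 2-(4-oxocyclohexyl)acetic acid
Conditions: H2 (5 bar), 5% Pd/C, H2O, 80 °C (stop at 2 equiv H2)
Reagents that add atoms: none
Why: Pd-catalysed partial hydrogenation of a phenol stops at the cyclohexanone because the enol tautomerises to a ketone that binds Pd weakly, so the arene is dearomatised directly to the Cs-symmetric ketone with no stereocentre formed.

**Step 2**
Reactants: 2, 2-(4-oxocyclohexyl)acetic acid
Product: 3, N-methoxy-N-methyl-2-(4-oxocyclohexyl)acetamide
Conditions: MeNHOMe·HCl, EDC·HCl, HOBt, i-Pr2NEt, CH2Cl2, 0 °C → rt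
Reagents that add atoms: N,O-dimethylhydroxylamine hydrochloride, CNOC.Cl
Why: Standard carbodiimide amide coupling (Weinreb amide formation), in which the ketone is inert to the weakly nucleophilic hydroxylamine.

**Step 3 (key step)**
Reactants: 3, N-methoxy-N-methyl-2-(4-oxocyclohexyl)acetamide
Product: 4, 2-[(1R,3R)-3-chloro-4-oxocyclohexyl]-N-methoxy-N-methylacetamide (Cl trans to the side chain: Cl axial, side chain equatorial)
Conditions: NCS (1.1 equiv), 4,5-diphenylimidazolidine (20 mol %, the (4R,5R) or (4S,5S) enantiomer that delivers the 2R chloride), 2-nitrobenzoic acid (50 mol %), MeCN, −25 °C; use crude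
Reagents that add atoms: N-chlorosuccinimide, O=C1CCC(=O)N1Cl
Why: Proposed new method: the known enamine-catalysed enantioselective α-chlorination of cyclohexanones is used as a desymmetrisation, where the C2-symmetric aminal catalyst fixes the new C–Cl carbon and stereoelectronically preferred axial attack on the enamine half-chair (4-substituent equatorial) puts Cl trans to the side chain, so ring C1 and C3 are set together; the closest known reactions are the same catalyst system on cyclohexanone itself and enamine-catalysed desymmetrising aldol, α-aminoxylation and α-fluorination of 4-substituted cyclohexanones.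

**Step 4**
Reactants: 4, 2-[(1R,3R)-3-chloro-4-oxocyclohexyl]-N-methoxy-N-methylacetamide
Product: 5, 2-[(1R,3R,4S)-3-chloro-4-hydroxy-4-methylcyclohexyl]-N-methoxy-N-methylacetamide (OH cis to Cl; any 4R epimer is carried along)
Conditions: MeTi(Oi-Pr)3 (from MeLi + ClTi(Oi-Pr)3), THF, −40 → 0 °C
Reagents that add atoms: methyltriisopropoxytitanium, C[Ti](OC(C)C)(OC(C)C)OC(C)C
Why: Chemoselective, non-basic 1,2-addition to the activated α-chloro ketone (amide untouched, CHCl not epimerised), expected mainly anti to the axial C–Cl bond (Cornforth/Felkin–Anh), although the C4 configuration is irrelevant because this carbon is ionised in step 5.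

**Step 5**
Reactants: 5, 2-[(1R,3R,4S)-3-chloro-4-hydroxy-4-methylcyclohexyl]-N-methoxy-N-methylacetamide
Product: 6, 2-[(1R,3R,4R)-4-bromo-3-chloro-4-methylcyclohexyl]-N-methoxy-N-methylacetamide (Br and Cl trans-diaxial; Br cis and Cl trans to the side chain)
Conditions: TMSBr (2 equiv), CH2Cl2, −20 → 0 °C; evaporate, use crude
Reagents that add atoms: bromotrimethylsilane, C[Si](C)(C)Br
Why: SN1 substitution of the tertiary alcohol with neighbouring-group participation, in which the antiperiplanar axial C–Cl shields the lower face of the tertiary cation so bromide adds axially from the opposite face, giving the trans-diaxial tert-bromide from either carbinol epimer (any E1 olefin re-adds HBr to the same cation).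

**Step 6**
Reactants: 6, 2-[(1R,3R,4R)-4-bromo-3-chloro-4-methylcyclohexyl]-N-methoxy-N-methylacetamide
Product: 7, 2-[(1R,3S,4S)-3-bromo-4-chloro-4-methylcyclohexyl]-N-methoxy-N-methylacetamide (Br, Cl and side chain equatorial; CH3 axial)
Conditions: MeNO2, 70 °C, dark, N2
Reagents that add atoms: none
Why: Diaxial→diequatorial 1,2-interchange (dyotropic rearrangement) of a trans-diaxial vicinal dihalide, in which Br and Cl swap carbons on opposite faces with inversion at both centres, stereospecifically giving tert-Cl trans and sec-Br cis to the side chain (the pairing favoured in polar solvent), which fixes ring C3 and C4 in their final configuration.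

**Step 7**
Reactants: 7, 2-[(1R,3S,4S)-3-bromo-4-chloro-4-methylcyclohexyl]-N-methoxy-N-methylacetamide; 8, prenyl bromide (1-bromo-3-methylbut-2-ene)
Product: 9, 2-[(1S,3S,4S)-3-bromo-4-chloro-4-methylcyclohexyl]-N-methoxy-N,5-dimethylhex-4-enamide (C2 epimer mixture; the ring C1 descriptor changes from R to S only through CIP priorities)
Conditions: LDA (1.05 equiv), THF, −78 °C; then 8, −78 → −50 °C
Reagents that add atoms: prenyl bromide (8), CC(C)=CCBr
Why: Alkylation of the Weinreb amide lithium enolate with a reactive allylic bromide at −78 °C, where the equatorial sec-bromide and tert-chloride (no antiperiplanar ring H) are inert; the new α-centre is an inconsequential epimer mixture because it becomes sp2 in step 11.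

**Step 8**
Reactants: 9, 2-[(1S,3S,4S)-3-bromo-4-chloro-4-methylcyclohexyl]-N-methoxy-N,5-dimethylhex-4-enamide
Product: 10, 3-[(1S,3S,4S)-3-bromo-4-chloro-4-methylcyclohexyl]-6-methylhept-5-en-2-one
Conditions: MeMgBr (1.5 equiv), THF, 0 °C; aq. NH4Cl
Reagents that add atoms: methylmagnesium bromide, C[Mg]Br
Why: Weinreb ketone synthesis, in which the chelated tetrahedral intermediate prevents over-addition and the Grignard reagent leaves the alkyl halides alone at 0 °C.

**Step 9**
Reactants: 10, 3-[(1S,3S,4S)-3-bromo-4-chloro-4-methylcyclohexyl]-6-methylhept-5-en-2-one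
Product: 11, 3-[(1S,3S,4S)-3-bromo-4-chloro-4-methylcyclohexyl]-4-[(2S)-3,3-dimethyloxiran-2-yl]butan-2-one
Conditions: ent-Shi ketone (L-fructose-derived, 30 mol %), Oxone, K2CO3, Bu4NHSO4, MeCN–DMM–aq. buffer (pH 10.5), 0 °C
Reagents that add atoms: potassium peroxymonosulfate (Oxone), [K+].[O-]S(=O)(=O)OO
Why: Shi asymmetric epoxidation (chiral dioxirane, spiro transition state) of the electron-rich trisubstituted prenyl olefin is reagent-controlled and gives the 2S epoxide with the L-series ketone, while the buffered conditions leave ketone and halides untouched.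

**Step 10**
Reactants: 11, 3-[(1S,3S,4S)-3-bromo-4-chloro-4-methylcyclohexyl]-4-[(2S)-3,3-dimethyloxiran-2-yl]butan-2-one
Product: 12, (5R)-5-bromo-3-[(1S,3S,4S)-3-bromo-4-chloro-4-methylcyclohexyl]-6-hydroxy-6-methylheptan-2-one (may sit partly as the cyclic hemiketal)
Conditions: Li2NiBr4 (from LiBr + NiBr2), THF, 0 °C → rt
Reagents that add atoms: dilithium tetrabromonickelate, [Li+].[Li+].Br[Ni-2](Br)(Br)Br
Why: Soft nucleophilic bromide opens the trisubstituted epoxide by SN2 at the less hindered secondary carbon with inversion, turning the S epoxide carbon into the R C–Br centre and freeing the tertiary alcohol.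

**Step 11**
Reactants: 12, (5R)-5-bromo-3-[(1S,3S,4S)-3-bromo-4-chloro-4-methylcyclohexyl]-6-hydroxy-6-methylheptan-2-one
Product: 13, laucapyranoid A, (3R)-3-bromo-5-[(1S,3S,4S)-3-bromo-4-chloro-4-methylcyclohexyl]-2,2,6-trimethyl-3,4-dihydro-2H-pyran
Conditions: PPTS (10 mol %), PhMe, 4 Å MS, 60 °C
Reagents that add atoms: none
Why: Acid-catalysed cyclodehydration of the δ-hydroxy ketone through the six-membered hemiketal/oxocarbenium ion, which loses the ring-adjacent α-proton to give the more stable tetrasubstituted endocyclic enol ether, converging both α-epimers and leaving all four stereocentres untouched.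

## Compound list

1 | 4-hydroxyphenylacetic acid | OC(=O)Cc1ccc(O)cc1 | starting material
2 | 2-(4-oxocyclohexyl)acetic acid | OC(=O)CC1CCC(=O)CC1 | intermediate
3 | N-methoxy-N-methyl-2-(4-oxocyclohexyl)acetamide | CON(C)C(=O)CC1CCC(=O)CC1 | intermediate
4 | 2-[(1R,3R)-3-chloro-4-oxocyclohexyl]-N-methoxy-N-methylacetamide | CON(C)C(=O)C[C@H]1CCC(=O)[C@H](Cl)C1 | intermediate
5 | 2-[(1R,3R,4S)-3-chloro-4-hydroxy-4-methylcyclohexyl]-N-methoxy-N-methylacetamide | CON(C)C(=O)C[C@H]1CC[C@](C)(O)[C@H](Cl)C1 | intermediate
6 | 2-[(1R,3R,4R)-4-bromo-3-chloro-4-methylcyclohexyl]-N-methoxy-N-methylacetamide | CON(C)C(=O)C[C@H]1CC[C@](Br)(C)[C@H](Cl)C1 | intermediate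
7 | 2-[(1R,3S,4S)-3-bromo-4-chloro-4-methylcyclohexyl]-N-methoxy-N-methylacetamide | CON(C)C(=O)C[C@H]1CC[C@](C)(Cl)[C@@H](Br)C1 | intermediate
8 | prenyl bromide (1-bromo-3-methylbut-2-ene) | CC(C)=CCBr | starting material
9 | 2-[(1S,3S,4S)-3-bromo-4-chloro-4-methylcyclohexyl]-N-methoxy-N,5-dimethylhex-4-enamide (C2 epimers) | CON(C)C(=O)C(CC=C(C)C)[C@H]1CC[C@](C)(Cl)[C@@H](Br)C1 | intermediate
10 | 3-[(1S,3S,4S)-3-bromo-4-chloro-4-methylcyclohexyl]-6-methylhept-5-en-2-one (C3 epimers) | CC(=O)C(CC=C(C)C)[C@H]1CC[C@](C)(Cl)[C@@H](Br)C1 | intermediate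
11 | 3-[(1S,3S,4S)-3-bromo-4-chloro-4-methylcyclohexyl]-4-[(2S)-3,3-dimethyloxiran-2-yl]butan-2-one (C3 epimers) | CC(=O)C(C[C@@H]2OC2(C)C)[C@H]1CC[C@](C)(Cl)[C@@H](Br)C1 | intermediate
12 | (5R)-5-bromo-3-[(1S,3S,4S)-3-bromo-4-chloro-4-methylcyclohexyl]-6-hydroxy-6-methylheptan-2-one (C3 epimers) | CC(=O)C(C[C@@H](Br)C(C)(C)O)[C@H]1CC[C@](C)(Cl)[C@@H](Br)C1 | intermediate
13 | laucapyranoid A, (3R)-3-bromo-5-[(1S,3S,4S)-3-bromo-4-chloro-4-methylcyclohexyl]-2,2,6-trimethyl-3,4-dihydro-2H-pyran | CC1=C([C@H]2CC[C@](C)(Cl)[C@@H](Br)C2)C[C@@H](Br)C(C)(C)O1 | target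

## Summary

Total steps: 11. Longest linear sequence: 11 (from 1; compound 8 is purchased).

Steps most likely to fail, with fallbacks:

1. **Step 3** (desymmetrising α-chlorination: ee, trans/cis ratio, over-chlorination). Fallback: build the ring stereocentre from p-tolylacetic acid instead. Birch reduction gives the 1,4-diene acid; carboxyl-directed Ir-catalysed asymmetric hydrogenation of the β,γ-olefin gives (S)-2-(4-methylcyclohex-3-enyl)acetic acid; after Weinreb amide formation, substrate-controlled trans-diaxial chlorohydroxylation (TCCA, aq. acetone) gives the C4 epimer of 5, which rejoins at step 5.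

2. **Step 6** (with step 5: the halogen interchange may stop at an equilibrium mixture, or the tertiary bromide may lose HBr). Fallback: install the diequatorial pair without interchange. From the (S)-alkene amide of fallback 1, catalyst-controlled Shi epoxidation anti to the side chain, HBr opening at the tertiary carbon (trans-diaxial tert-Br/sec-OH), then PPh3/NCS; the anti bromine participates to form the bromonium ion cis to the side chain, and chloride opens it at the tertiary carbon to give 7 directly.

3. **Step 10** (bromide may attack the tertiary carbon, or the ketone oxygen may open the epoxide). Fallback: form the C–Br and C–O bonds in one bromonium step. Enantioselective bromocyclisation of ketone 10 (chiral Lewis-base catalyst with DBDMH), with 6-endo capture by the carbonyl oxygen and loss of H+, gives 13 directly and replaces steps 9–11.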